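**Retrosynthetic overview**

- Ring A carries C5–OH, C6–H, C7–OMe and the C8 side chain in a row, with O1 on C8a and the C4 carbonyl on C4a. A vinylketene O=C=C(chain)–C8a=C4a and methoxyacetylene assemble exactly this pattern, so ring A is disconnected last, at C8–C8a, C5–C6, C7–C8 and C4a–C5.
- The benzannulation precursor is a diazo ketone on C6 of an (S)-2-phenyl-2,3-dihydropyran-4-one, in which O1 already sits on the future C8a and the chain on the diazo carbon (future C8).
- The diazo ketone is made from the pyranone-6-carbonyl chloride and a side-chain aldehyde enamine, followed by sulfonyl azide diazo transfer to the aminomethylene ketone. This avoids any carbanion or strong base next to the ring's C4 carbonyl and C3–H2, which would compete in an organometallic addition or an enolate acylation.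
- Ring C comes from ethyl (S)-3-hydroxy-3-phenylpropanoate (source of C2) by methyl ketone formation, oxalate Claisen condensation and acid cyclodehydration.
- Order of rings: ring B is bought, ring C is closed in step 5, ring A in step 13; desilylation ends the route.

Key step: step 13

Assumption: methoxyacetylene is not a stock chemical and is therefore prepared (step 12). The quaternary carbon of 21, C4a of 23 and the alkene geometry of 15 are transient stereo-elements and are left undefined.

**Route**

Step 1
Reactants: 1 ethyl (S)-3-hydroxy-3-phenylpropanoate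
Product: 2 (S)-3-hydroxy-N-methoxy-N-methyl-3-phenylpropanamide
Conditions: MeNH(OMe)·HCl, i-PrMgCl (excess), THF, −20 → 0 °C
Reagents that add atoms: N,O-dimethylhydroxylamine hydrochloride, CNOC.Cl
Why: Weinreb amide formation by aminolysis of the ester with the chloromagnesium amide, the hydroxyl being masked in the flask as its magnesium alkoxide, which also blocks β-elimination and leaves the stereocentre untouched.

Step 2
Reactants: 2 (S)-3-hydroxy-N-methoxy-N-methyl-3-phenylpropanamide
Product: 3 (S)-3-(tert-butyldimethylsilyloxy)-N-methoxy-N-methyl-3-phenylpropanamide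
Conditions: TBSCl, imidazole, DMF, rt
Reagents that add atoms: TBSCl, CC(C)(C)[Si](C)(C)Cl
Why: Standard silyl ether protection of a secondary benzylic alcohol, needed so that the later enolate chemistry meets no free hydroxyl and no retro-aldol pathway.

Step 3
Reactants: 3 (S)-3-(tert-butyldimethylsilyloxy)-N-methoxy-N-methyl-3-phenylpropanamide
Product: 4 (S)-4-(tert-butyldimethylsilyloxy)-4-phenylbutan-2-one
Conditions: MeMgBr, THF, 0 °C
Reagents that add atoms: MeMgBr, C[Mg]Br
Why: Weinreb ketone synthesis, in which the chelated tetrahedral adduct holds the reaction at the methyl ketone stage.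

Step 4
Reactants: 4 (S)-4-(tert-butyldimethylsilyloxy)-4-phenylbutan-2-one; 5 di-tert-butyl oxalate
Product: 6 tert-butyl (S)-6-(tert-butyldimethylsilyloxy)-2,4-dioxo-6-phenylhexanoate
Conditions: LiN(SiMe3)2 (2.1 equiv), THF, −78 °C; then 5, −78 → 0 °C; cold 1 M HCl work-up
Reagents that add atoms: none
Why: Crossed Claisen condensation of the kinetic methyl-side lithium enolate with a non-enolisable oxalate, the second equivalent of base storing the product as its stable diketonate.

Step 5
Reactants: 6 tert-butyl (S)-6-(tert-butyldimethylsilyloxy)-2,4-dioxo-6-phenylhexanoate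
Product: 7 (S)-4-oxo-2-phenyl-3,4-dihydro-2H-pyran-6-carboxylic acid
Conditions: TFA, CH2Cl2, trace H2O, 0 °C → rt
Reagents that add atoms: none
Why: Acid removes the silyl ether and the tert-butyl ester, and the freed hydroxyl adds to the C2 ketone and dehydrates (cyclodehydration of a δ-hydroxy-1,3-diketone to a 2,3-dihydropyran-4-one), closing ring C with the C–O bond of the stereocentre intact so that S is retained.

Step 6
Reactants: 8 ethyl 4-bromobutanoate
Product: 9 5-bromo-2-methylpentan-2-ol
Conditions: MeMgBr (2.2 equiv), Et2O, −20 → 0 °C; cold aq. NH4Cl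
Reagents that add atoms: MeMgBr, C[Mg]Br
Why: Double Grignard addition to the ester gives the tertiary alcohol, while the primary bromide is inert to MeMgBr at this temperature and the cold quench prevents closure of the alkoxide to 2,2-dimethyltetrahydrofuran.

Step 7
Reactants: 9 5-bromo-2-methylpentan-2-ol
Product: 10 (5-bromo-2-methylpentan-2-yl)oxy(triethyl)silane
Conditions: TESOTf, 2,6-lutidine, CH2Cl2, −78 → 0 °C
Reagents that add atoms: TESOTf, CC[Si](CC)(CC)OS(=O)(=O)C(F)(F)F
Why: Silylation of a hindered tertiary alcohol with a silyl triflate, giving an ether that survives Grignard formation and would otherwise be a ketene trap in the key step.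

Step 8
Reactants: 10 (5-bromo-2-methylpentan-2-yl)oxy(triethyl)silane
Product: 12 5-methyl-5-(triethylsilyloxy)hexanal, via Grignard reagent 11 (not isolated)
Conditions: Mg, THF, 45 °C; DMF, 0 °C; aq. NH4Cl
Reagents that add atoms: DMF, CN(C)C=O
Why: Bouveault formylation of the primary Grignard reagent with DMF, whose hemiaminal salt releases the aldehyde only on work-up.

Step 9
Reactants: 12 5-methyl-5-(triethylsilyloxy)hexanal
Product: 13 4-[(E)-5-methyl-5-(triethylsilyloxy)hex-1-en-1-yl]morpholine
Conditions: morpholine, 4 Å molecular sieves, toluene, rt; filter, concentrate under high vacuum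
Reagents that add atoms: morpholine, C1COCCN1
Why: Dehydrative condensation of an unbranched aldehyde with a secondary amine gives the E enamine, the carbon nucleophile for the next step.

Step 10
Reactants: 7 (S)-4-oxo-2-phenyl-3,4-dihydro-2H-pyran-6-carboxylic acid; 13 4-[(E)-5-methyl-5-(triethylsilyloxy)hex-1-en-1-yl]morpholine
Product: 15 (S)-6-[5-methyl-2-(morpholin-4-ylmethylidene)-5-(triethylsilyloxy)hexanoyl]-2-phenyl-2,3-dihydro-4H-pyran-4-one, via acid chloride 14 (not isolated)
Conditions: (COCl)2, cat. DMF, CH2Cl2, 0 °C → rt, evaporate; then 13, Et3N, CH2Cl2, −20 °C → rt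
Reagents that add atoms: none
Why: Stork enamine C-acylation by an acid chloride that has no α-hydrogen, followed by deprotonation of the iminium by Et3N to the vinylogous amide, joins the two fragments without exposing the ring's C4 carbonyl or C3–H2 to an organometallic or a strong base.

Step 11
Reactants: 15 (S)-6-[5-methyl-2-(morpholin-4-ylmethylidene)-5-(triethylsilyloxy)hexanoyl]-2-phenyl-2,3-dihydro-4H-pyran-4-one
Product: 16 (S)-6-[2-diazo-5-methyl-5-(triethylsilyloxy)hexanoyl]-2-phenyl-2,3-dihydro-4H-pyran-4-one
Conditions: 4-acetamidobenzenesulfonyl azide, MeCN, 0 °C → rt, shielded from light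
Reagents that add atoms: 4-acetamidobenzenesulfonyl azide (p-ABSA), CC(=O)Nc1ccc(cc1)S(=O)(=O)N=[N+]=[N-]
Why: Diazo transfer to an α-aminomethylene ketone, in which the azide adds across the enamine C=C and the triazoline fragments to the N-sulfonylformamidine, places the diazo group regiospecifically on the carbon between the carbonyl and the chain.

Step 12
Reactants: 17 chloroacetaldehyde dimethyl acetal
Product: 19 methoxyacetylene, via sodium methoxyethynide 18 (not isolated)
Conditions: NaNH2 (3 equiv), liq. NH3, −33 °C; evaporate NH3; satd aq. NaCl, −20 °C; distil into cold ClCH2CH2Cl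
Reagents that add atoms: none
Why: Twofold base-induced elimination (methanol, then HCl) from the chloroacetal gives the alkoxyacetylene, held as its sodium acetylide until the cold aqueous quench.

Step 13
Reactants: 16 (S)-6-[2-diazo-5-methyl-5-(triethylsilyloxy)hexanoyl]-2-phenyl-2,3-dihydro-4H-pyran-4-one; 19 methoxyacetylene
Product: 24 (S)-5-hydroxy-7-methoxy-8-[3-methyl-3-(triethylsilyloxy)butyl]flavanone, via vinylketene 20 (not isolated), via cyclobutenone 21 (not isolated), via dienylketene 22 (not isolated), via cyclohexadienone 23 (not isolated)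
Conditions: 19 (5 equiv), ClCH2CH2Cl, hν (300 nm, Pyrex), 15 °C, sealed vessel; then vent excess alkyne, 80 °C
Reagents that add atoms: none
Why: Light expels N2 and pyranone C6 (future C8a) shifts from the acyl carbon (future C5) to the diazo carbon (future C8) in a photochemical Wolff rearrangement, giving vinylketene 20, which adds methoxyacetylene by (2+2) cycloaddition to 21; on warming, 21 opens by 4π cleavage of C5–C8 to dienylketene 22, which closes by 6π electrocyclisation to 23 and enolises to the phenol. The closest known reaction type is the second-generation Danheiser benzannulation of α'-diazo enones with alkoxyacetylenes. Ring A is closed by the 6π electrocyclisation that joins ketene carbon C5 to C4a, after the Wolff shift has made C8–C8a and the cycloaddition C5–C6 and C7–C8. No new stereocentre survives, since the quaternary carbon of 21 and C4a of 23 are erased, and C2 of ring C is a spectator whose bonds are not touched. The step needs the methoxy group meta to the new phenol, and this is secured by the polarity of the ynol ether, whose unsubstituted nucleophilic carbon bonds to the electrophilic ketene carbon while the methoxy carbon bonds to C8. The ring opening is reversible and only the dienylketene with the pyranone turned inward can cyclise, and because O1 is bonded to C8a and the chain to C8 from the outset, neither phenol differentiation nor a 6- versus 8-alkyl question arises.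

Step 14
Reactants: 24 (S)-5-hydroxy-7-methoxy-8-[3-methyl-3-(triethylsilyloxy)butyl]flavanone
Product: 25 (2S)-5-hydroxy-8-(3-hydroxy-3-methylbutyl)-7-methoxy-2-phenylchroman-4-one (CNP0160063.1)
Conditions: HF·pyridine, pyridine, THF, 0 °C → rt
Reagents that add atoms: none
Why: Fluoride cleavage of the tertiary triethylsilyl ether in a buffered acidic medium, which avoids the base-induced opening of the flavanone to a chalcone and so keeps C2 as S.

**Compound list**

1 | ethyl (S)-3-hydroxy-3-phenylpropanoate | CCOC(=O)C[C@H](O)c1ccccc1 | starting material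
2 | (S)-3-hydroxy-N-methoxy-N-methyl-3-phenylpropanamide | CON(C)C(=O)C[C@H](O)c1ccccc1 | intermediate
3 | (S)-3-(tert-butyldimethylsilyloxy)-N-methoxy-N-methyl-3-phenylpropanamide | CON(C)C(=O)C[C@H](O[Si](C)(C)C(C)(C)C)c1ccccc1 | intermediate
4 | (S)-4-(tert-butyldimethylsilyloxy)-4-phenylbutan-2-one | CC(=O)C[C@H](O[Si](C)(C)C(C)(C)C)c1ccccc1 | intermediate
5 | di-tert-butyl oxalate | CC(C)(C)OC(=O)C(=O)OC(C)(C)C | starting material
6 | tert-butyl (S)-6-(tert-butyldimethylsilyloxy)-2,4-dioxo-6-phenylhexanoate (drawn as the diketone, largely enolised) | CC(C)(C)OC(=O)C(=O)CC(=O)C[C@H](O[Si](C)(C)C(C)(C)C)c1ccccc1 | intermediate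
7 | (S)-4-oxo-2-phenyl-3,4-dihydro-2H-pyran-6-carboxylic acid | O=C1C[C@@H](c2ccccc2)OC(C(=O)O)=C1 | intermediate
8 | ethyl 4-bromobutanoate | CCOC(=O)CCCBr | starting material
9 | 5-bromo-2-methylpentan-2-ol | CC(C)(O)CCCBr | intermediate
10 | (5-bromo-2-methylpentan-2-yl)oxy(triethyl)silane | CC[Si](CC)(CC)OC(C)(C)CCCBr | intermediate
11 | [4-methyl-4-(triethylsilyloxy)pentyl]magnesium bromide | CC[Si](CC)(CC)OC(C)(C)CCC[Mg]Br | intermediate
12 | 5-methyl-5-(triethylsilyloxy)hexanal | CC[Si](CC)(CC)OC(C)(C)CCCC=O | intermediate
13 | 4-[(E)-5-methyl-5-(triethylsilyloxy)hex-1-en-1-yl]morpholine | CC[Si](CC)(CC)OC(C)(C)CC/C=C/N1CCOCC1 | intermediate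
14 | (S)-4-oxo-2-phenyl-3,4-dihydro-2H-pyran-6-carbonyl chloride | O=C1C[C@@H](c2ccccc2)OC(C(=O)Cl)=C1 | intermediate
15 | (S)-6-[5-methyl-2-(morpholin-4-ylmethylidene)-5-(triethylsilyloxy)hexanoyl]-2-phenyl-2,3-dihydro-4H-pyran-4-one | O=C1C[C@@H](c2ccccc2)OC(C(=O)C(=CN3CCOCC3)CCC(C)(C)O[Si](CC)(CC)CC)=C1 | intermediate
16 | (S)-6-[2-diazo-5-methyl-5-(triethylsilyloxy)hexanoyl]-2-phenyl-2,3-dihydro-4H-pyran-4-one | O=C1C[C@@H](c2ccccc2)OC(C(=O)C(=[N+]=[N-])CCC(C)(C)O[Si](CC)(CC)CC)=C1 | intermediate
17 | chloroacetaldehyde dimethyl acetal | COC(CCl)OC | starting material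
18 | sodium methoxyethynide | COC#[C-].[Na+] | intermediate
19 | methoxyacetylene | COC#C | intermediate
20 | 5-methyl-2-[(S)-4-oxo-2-phenyl-3,4-dihydro-2H-pyran-6-yl]-5-(triethylsilyloxy)hex-1-en-1-one (vinylketene) | O=C=C(CCC(C)(C)O[Si](CC)(CC)CC)C1=CC(=O)C[C@@H](c2ccccc2)O1 | intermediate
21 | 3-methoxy-4-[3-methyl-3-(triethylsilyloxy)butyl]-4-[(S)-4-oxo-2-phenyl-3,4-dihydro-2H-pyran-6-yl]cyclobut-2-en-1-one (both epimers at the quaternary carbon) | O=C1C=C(OC)C1(CCC(C)(C)O[Si](CC)(CC)CC)C3=CC(=O)C[C@@H](c2ccccc2)O3 | intermediate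
22 | 3-methoxy-7-methyl-4-[(S)-4-oxo-2-phenyl-3,4-dihydro-2H-pyran-6-yl]-7-(triethylsilyloxy)octa-1,3-dien-1-one (ketenyl carbon cis to the pyranyl group) | O=C=C/C(OC)=C(/CCC(C)(C)O[Si](CC)(CC)CC)C1=CC(=O)C[C@@H](c2ccccc2)O1 | intermediate
23 | (2S)-7-methoxy-8-[3-methyl-3-(triethylsilyloxy)butyl]-2-phenyl-2,3-dihydro-4aH-chromene-4,5-dione (keto tautomer of 24, both C4a epimers) | O=C1C=C(OC)C(CCC(C)(C)O[Si](CC)(CC)CC)=C2O[C@H](c3ccccc3)CC(=O)C12 | intermediate
24 | (S)-5-hydroxy-7-methoxy-8-[3-methyl-3-(triethylsilyloxy)butyl]flavanone | COc1cc(O)c2c(c1CCC(C)(C)O[Si](CC)(CC)CC)O[C@H](c1ccccc1)CC2=O | intermediate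
25 | (2S)-5-hydroxy-8-(3-hydroxy-3-methylbutyl)-7-methoxy-2-phenylchroman-4-one | COc1cc(O)c2c(c1CCC(C)(C)O)O[C@H](c1ccccc1)CC2=O | target

**Step count**

Total steps: 14. Longest linear sequence: 9 (steps 1, 2, 3, 4, 5, 10, 11, 13, 14).

**Steps most likely to fail**

Step 13. The ketene may be lost before the alkyne captures it, by dimerisation or by acylation of the product phenol. The excited pyranone enone may also undergo photocycloaddition with the alkyne, or the carbene may undergo a 1,2-hydrogen shift from the neighbouring CH2. The fallback separates the Wolff event from the ketene–alkyne chemistry and sets out from 16. Irradiation of 16 in aqueous THF without alkyne lets water trap the ketene (Arndt–Eistert homologation) and should give 5-methyl-2-[(S)-4-oxo-2-phenyl-3,4-dihydro-2H-pyran-6-yl]-5-(triethylsilyloxy)hexanoic acid F1. The Ghosez reagent (1-chloro-N,N,2-trimethylprop-1-en-1-amine) under neutral conditions converts it into 5-methyl-2-[(S)-4-oxo-2-phenyl-3,4-dihydro-2H-pyran-6-yl]-5-(triethylsilyloxy)hexanoyl chloride F2. Slow addition of Et3N to F2 and excess 19 in CH2Cl2 in the dark generates vinylketene 20 by dehydrochlorination. Its cycloaddition gives cyclobutenone 21, and heating at 80 °C leads on to 24, where the route is rejoined.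

Step 10. The enamine may be acylated on nitrogen, may add in conjugate fashion to the enedione, or may hydrolyse before C-acylation. The fallback sets out from bromide 10 and acid chloride 14 and joins them through a diazoalkane. Oxidation of 10 with Me3NO in DMSO should give 4-methyl-4-(triethylsilyloxy)pentanal F3. Excess hydrazine hydrate converts it into [4-methyl-4-(triethylsilyloxy)pentylidene]hydrazine F4. Dehydrogenation with (COCl)2/DMSO/Et3N at −78 °C gives a cold solution of 1-diazo-4-methyl-4-(triethylsilyloxy)pentane F5. Acylation of F5 with 14 in the presence of Et3N gives diazo ketone 16 directly, so the route is rejoined at 16 and compound 15 is bypassed.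

Step 11. The push–pull enaminone may be too poor a nucleophile for the sulfonyl azide, so that cycloaddition is slow and the azide or the product decomposes first. The fallback sets out from 15. Mild aqueous acid (wet silica gel with oxalic acid) hydrolyses the enamine to 5-methyl-2-[(S)-4-oxo-2-phenyl-3,4-dihydro-2H-pyran-6-carbonyl]-5-(triethylsilyloxy)hexanal F6, an enolised α-formyl ketone. Deformylative Regitz diazo transfer with MsN3 and Et3N in MeCN then gives 16, where the route is rejoined.

**Further compounds**

F1 | step 13 | 5-methyl-2-[(S)-4-oxo-2-phenyl-3,4-dihydro-2H-pyran-6-yl]-5-(triethylsilyloxy)hexanoic acid | O=C1C[C@@H](c2ccccc2)OC(C(CCC(C)(C)O[Si](CC)(CC)CC)C(=O)O)=C1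
F2 | step 13 | 5-methyl-2-[(S)-4-oxo-2-phenyl-3,4-dihydro-2H-pyran-6-yl]-5-(triethylsilyloxy)hexanoyl chloride | O=C1C[C@@H](c2ccccc2)OC(C(CCC(C)(C)O[Si](CC)(CC)CC)C(Cl)=O)=C1
F3 | step 10 | 4-methyl-4-(triethylsilyloxy)pentanal | CC[Si](CC)(CC)OC(C)(C)CCC=O
F4 | step 10 | [4-methyl-4-(triethylsilyloxy)pentylidene]hydrazine | CC[Si](CC)(CC)OC(C)(C)CCC=NN
F5 | step 10 | 1-diazo-4-methyl-4-(triethylsilyloxy)pentane | CC[Si](CC)(CC)OC(C)(C)CCC=[N+]=[N-]
F6 | step 11 | 5-methyl-2-[(S)-4-oxo-2-phenyl-3,4-dihydro-2H-pyran-6-carbonyl]-5-(triethylsilyloxy)hexanal | O=CC(CCC(C)(C)O[Si](CC)(CC)CC)C(=O)C1=CC(=O)C[C@@H](c2ccccc2)O1
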